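**Strategy**

Everything rests on cutting the exocyclic bond between ring carbon C5 of the 1,2-dioxolane and the first CH2 of the side chain. Because C5 is bound to peroxide oxygen O1, a 5-methoxy-1,2-dioxolane that already holds the C3 quaternary centre and the acetate arm can be ionised to a peroxycarbenium ion. In one operation this ion is captured by a dialkylzinc carrying the complete (R)-configured dienyl chain: the two halves are joined and the C5 quaternary centre is set by C3, with entry anti to the CH2CO2Me arm. The precursors are cyclic peroxyketal ester 9, made from an enantioenriched oxetane and hydrogen peroxide, and alkyl chloride 18.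

Key step: step 9

Assumption: in step 2 the sense of asymmetric induction is taken from simple alkyl methyl ketones and is to be checked on oxetane 4; should it be opposite, the (S)-binaphthoxide catalyst is used instead.

**Route**

Step 1
Reactants: 1 pentane-2,4-dione
Product: 2 1-(2-methyl-1,3-dioxolan-2-yl)propan-2-one
Conditions: HOCH2CH2OH (1.0 equiv), TsOH·H2O (cat.), benzene, reflux, azeotropic removal of water
Reagents that add atoms: ethane-1,2-diol, OCCO
Why: Acid-catalysed mono-ketalisation; one equivalent of diol and the lower reactivity of the remaining β-ketal ketone should stop the reaction at 2.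

Step 2
Reactants: 2 1-(2-methyl-1,3-dioxolan-2-yl)propan-2-one
Product: 4 (2S)-2-methyl-2-[(2-methyl-1,3-dioxolan-2-yl)methyl]oxetane, via epoxide 3 (not isolated)
Conditions: Me3S(O)I, NaH, THF; then 2, LaLi3[(R)-binaphthoxide]3 (5 then 15 mol %), [2,4,6-(MeO)3C6H2]3P=O, MS 5 Å, THF, rt, then second portion of ylide, 45 °C
Reagents that add atoms: trimethylsulfoxonium iodide, C[S+](C)(C)=O.[I-]
Why: Catalytic asymmetric Corey–Chaykovsky methylenation, in which the lanthanum–lithium binaphthoxide catalyst directs the sulfoxonium ylide to one face of the methyl ketone (CH3 against the ketal-bearing CH2) to set the quaternary C–O centre in epoxide 3, followed by ring expansion with a second ylide at the CH2 terminus that does not touch this centre.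

Step 3
Reactants: 4 (2S)-2-methyl-2-[(2-methyl-1,3-dioxolan-2-yl)methyl]oxetane
Product: 6 2-[(3R)-5-methoxy-3,5-dimethyl-1,2-dioxolan-3-yl]ethan-1-ol (both C5 epimers), via hydroperoxide 5 (not isolated)
Conditions: (i) H2O2 (anhydrous, in Et2O), TMSOTf (0.1 equiv), Et2O, −78 to 0 °C; aqueous wash; (ii) MeOH, TsOH·H2O (cat.), rt
Reagents that add atoms: hydrogen peroxide, OO; methanol, CO
Why: Lewis-acid-promoted perhydrolysis of the 2,2-disubstituted oxetane, in which H2O2 should attack the tertiary carbon with inversion to give (3R)-hydroperoxide 5, followed by acid-catalysed transketalisation in methanol in which the OOH group closes the 1,2-dioxolane (5-exo) on the former ketal carbon.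

Step 4
Reactants: 6 2-[(3R)-5-methoxy-3,5-dimethyl-1,2-dioxolan-3-yl]ethan-1-ol
Product: 8 2-[(3S)-5-methoxy-3,5-dimethyl-1,2-dioxolan-3-yl]acetic acid, via aldehyde 7 (not isolated)
Conditions: TEMPO (0.2 equiv), PhI(OAc)2 (2.2 equiv), NaHCO3, MeCN–H2O, 0 °C to rt
Reagents that add atoms: water, O
Why: Oxoammonium (TEMPO) oxidation of the primary alcohol through aldehyde 7 and its hydrate to the acid, under buffered conditions that dialkyl peroxides and peroxyketals should tolerate (the descriptor at C3 changes only because the priorities change).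

Step 5
Reactants: 8 2-[(3S)-5-methoxy-3,5-dimethyl-1,2-dioxolan-3-yl]acetic acid
Product: 9 methyl 2-[(3S)-5-methoxy-3,5-dimethyl-1,2-dioxolan-3-yl]acetate
Conditions: MeI, K2CO3, DMF, rt
Reagents that add atoms: iodomethane, CI
Why: SN2 O-alkylation of the carboxylate under mild base, which should leave the peroxyketal untouched.

Step 6
Reactants: 10 5-chloropent-1-yne
Product: 12 (1E)-5-chloro-1-iodopent-1-ene, via alkenylzirconocene 11 (not isolated)
Conditions: Cp2Zr(H)Cl, THF, rt; then I2, 0 °C
Reagents that add atoms: iodine, II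
Why: Hydrozirconation of the terminal alkyne is syn and places zirconium at the terminal carbon, and iodinolysis of the C–Zr bond proceeds with retention, so the (E)-iodide should result.

Step 7
Reactants: 13 [(1E)-buta-1,3-dien-1-yl]benzene and 12 (1E)-5-chloro-1-iodopent-1-ene
Product: 15 [(1E,5E)-9-chloronona-1,5-dien-1-yl]benzene, via alkylborane 14 (not isolated)
Conditions: 9-BBN, THF, 0 °C to rt; then 12, PdCl2(dppf) (3 mol %), 3 M aq NaOH, THF, 50 °C
Reagents that add atoms: none
Why: 9-BBN should add to the terminal double bond of the diene with boron at the terminal carbon, and the B-alkyl Suzuki–Miyaura coupling joins this carbon to the vinyl iodide with retention of the E geometry while the alkyl chloride stays inert.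

Step 8
Reactants: 15 [(1E,5E)-9-chloronona-1,5-dien-1-yl]benzene and 16 (2S)-1-bromo-3-chloro-2-methylpropane
Product: 18 [(1E,5E,11R)-12-chloro-11-methyldodeca-1,5-dien-1-yl]benzene, via Grignard reagent 17 (not isolated)
Conditions: Mg, THF, reflux; then 16, Li2CuCl4 (3 mol %), THF, −20 °C to rt
Reagents that add atoms: none
Why: Copper-catalysed cross-coupling of a primary alkyl Grignard reagent with the primary C–Br bond (far more reactive than C–Cl); the methyl-bearing stereocentre comes from 16 and is not involved.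

Step 9
Reactants: 9 methyl 2-[(3S)-5-methoxy-3,5-dimethyl-1,2-dioxolan-3-yl]acetate and 18 [(1E,5E,11R)-12-chloro-11-methyldodeca-1,5-dien-1-yl]benzene
Product: 22 methyl 2-[(3S,5R)-3,5-dimethyl-5-[(2R,7E,11E)-2-methyl-12-phenyldodeca-7,11-dien-1-yl]-1,2-dioxolan-3-yl]acetate, via Grignard reagent 19 (not isolated), via dialkylzinc 20 (not isolated), via peroxycarbenium triflate 21 (not isolated)
Conditions: (i) 18, Mg, THF, reflux; ZnCl2 (0.5 equiv), 0 °C to rt; solvent changed to CH2Cl2; (ii) 9, CH2Cl2, −78 °C, TMSOTf (1.1 equiv), −78 to −40 °C; aq NH4Cl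
Reagents that add atoms: none
Why: Proposed new method: TMSOTf should ionise the C5–OMe bond of cyclic peroxyketal 9 to peroxycarbenium ion 21, stabilised by the lone pair of ring oxygen O1, and dialkylzinc 20 should transfer its primary alkyl group to C5 before it can attack the O–O bond, because diorganozincs are expected to be inert toward dialkyl peroxides and esters at −78 °C when copper and nickel are absent. The closest known reaction types are the Lewis-acid-mediated substitution of 3-alkoxy-1,2-dioxolanes by allylsilanes and silyl ketene acetals through peroxycarbenium ions, and the TMSOTf-promoted transfer of alkyl groups from diorganozincs to oxocarbenium ions. No ring is closed in this step, since the 1,2-dioxolane is already in place. The new quaternary stereocentre C5 is controlled by C3 across the ring: the alkyl group should enter anti to the larger CH2CO2Me arm (a preference that participation of the ester carbonyl at the cationic carbon would reinforce), which places the side chain trans to the acetate arm as in (3S,5R)-22. The step needs C-alkylation to win over hydride transfer from the β-branched alkylzinc and over proton loss from 21; low temperature, a non-coordinating solvent and a copper-free zinc reagent are meant to secure this, and the side-chain stereocentre and both E-alkenes are not touched.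

Step 10
Reactants: 22 methyl 2-[(3S,5R)-3,5-dimethyl-5-[(2R,7E,11E)-2-methyl-12-phenyldodeca-7,11-dien-1-yl]-1,2-dioxolan-3-yl]acetate
Product: 23 2-[(3S,5R)-3,5-dimethyl-5-[(2R,7E,11E)-2-methyl-12-phenyldodeca-7,11-dien-1-yl]-1,2-dioxolan-3-yl]acetic acid
Conditions: LiOH, THF–H2O, 0 °C; then 1 M HCl to pH 3
Reagents that add atoms: lithium hydroxide, [Li+].[OH-]
Why: Saponification of the methyl ester, in which the tertiary dialkyl peroxide should be stable to cold aqueous hydroxide and the carboxylate formed resists retro-conjugate opening of the ring.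

**Compound list**

1 | pentane-2,4-dione | CC(=O)CC(C)=O | starting material
2 | 1-(2-methyl-1,3-dioxolan-2-yl)propan-2-one | CC(=O)CC1(C)OCCO1 | intermediate
3 | (2R)-2-methyl-2-[(2-methyl-1,3-dioxolan-2-yl)methyl]oxirane | CC1(OCCO1)C[C@]2(C)CO2 | intermediate (not isolated)
4 | (2S)-2-methyl-2-[(2-methyl-1,3-dioxolan-2-yl)methyl]oxetane | CC1(OCCO1)C[C@]2(C)CCO2 | intermediate
5 | (3R)-3-hydroperoxy-3-methyl-4-(2-methyl-1,3-dioxolan-2-yl)butan-1-ol | CC1(OCCO1)C[C@@](C)(CCO)OO | intermediate (not isolated)
6 | 2-[(3R)-5-methoxy-3,5-dimethyl-1,2-dioxolan-3-yl]ethan-1-ol (both C5 epimers) | COC1(C)C[C@@](C)(CCO)OO1 | intermediate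
7 | 2-[(3R)-5-methoxy-3,5-dimethyl-1,2-dioxolan-3-yl]acetaldehyde | COC1(C)C[C@@](C)(CC=O)OO1 | intermediate (not isolated)
8 | 2-[(3S)-5-methoxy-3,5-dimethyl-1,2-dioxolan-3-yl]acetic acid | COC1(C)C[C@@](C)(CC(=O)O)OO1 | intermediate
9 | methyl 2-[(3S)-5-methoxy-3,5-dimethyl-1,2-dioxolan-3-yl]acetate | COC1(C)C[C@@](C)(CC(=O)OC)OO1 | intermediate
10 | 5-chloropent-1-yne | C#CCCCCl | starting material
11 | chlorido[(1E)-5-chloropent-1-en-1-yl]bis(cyclopentadienyl)zirconium | Cl[Zr](/C=C/CCCCl)(C1C=CC=C1)C1C=CC=C1 | intermediate (not isolated)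
12 | (1E)-5-chloro-1-iodopent-1-ene | ClCCC/C=C/I | intermediate
13 | [(1E)-buta-1,3-dien-1-yl]benzene | C=C/C=C/c1ccccc1 | starting material
14 | 9-[(3E)-4-phenylbut-3-en-1-yl]-9-borabicyclo[3.3.1]nonane | c1ccccc1/C=C/CCB1C2CCCC1CCC2 | intermediate (not isolated)
15 | [(1E,5E)-9-chloronona-1,5-dien-1-yl]benzene | ClCCC/C=C/CC/C=C/c1ccccc1 | intermediate
16 | (2S)-1-bromo-3-chloro-2-methylpropane | C[C@H](CBr)CCl | starting material
17 | chlorido[(4E,8E)-9-phenylnona-4,8-dien-1-yl]magnesium | Cl[Mg]CCC/C=C/CC/C=C/c1ccccc1 | intermediate (not isolated)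
18 | [(1E,5E,11R)-12-chloro-11-methyldodeca-1,5-dien-1-yl]benzene | C[C@H](CCCC/C=C/CC/C=C/c1ccccc1)CCl | intermediate
19 | chlorido[(2R,7E,11E)-2-methyl-12-phenyldodeca-7,11-dien-1-yl]magnesium | C[C@H](CCCC/C=C/CC/C=C/c1ccccc1)C[Mg]Cl | intermediate (not isolated)
20 | bis[(2R,7E,11E)-2-methyl-12-phenyldodeca-7,11-dien-1-yl]zinc | C[C@H](CCCC/C=C/CC/C=C/c1ccccc1)C[Zn]C[C@H](C)CCCC/C=C/CC/C=C/c1ccccc1 | intermediate (not isolated)
21 | (3S)-3-(2-methoxy-2-oxoethyl)-3,5-dimethyl-1,2-dioxolan-5-ylium trifluoromethanesulfonate | C[C+]1C[C@@](C)(CC(=O)OC)OO1.[O-]S(=O)(=O)C(F)(F)F | intermediate (not isolated)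
22 | methyl 2-[(3S,5R)-3,5-dimethyl-5-[(2R,7E,11E)-2-methyl-12-phenyldodeca-7,11-dien-1-yl]-1,2-dioxolan-3-yl]acetate | C[C@H](CCCC/C=C/CC/C=C/c1ccccc1)C[C@]1(C)C[C@@](C)(CC(=O)OC)OO1 | intermediate
23 | 2-[(3S,5R)-3,5-dimethyl-5-[(2R,7E,11E)-2-methyl-12-phenyldodeca-7,11-dien-1-yl]-1,2-dioxolan-3-yl]acetic acid | C[C@H](CCCC/C=C/CC/C=C/c1ccccc1)C[C@]1(C)C[C@@](C)(CC(=O)O)OO1 | target

**Count**

Total steps: 10. Longest linear sequence: 7 steps (steps 1, 2, 3, 4, 5, 9, 10).

**Steps most likely to fail, with fallbacks**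

Step 9 (Proposed new method). The alkylzinc may deliver a β-hydride instead of its alkyl group, the organometal may attack the peroxide oxygen with ring opening, or the cation may lose a proton before capture; facial selectivity at C5 may also be low, in which case the C5 epimer would have to be separated. The fallback uses known chemistry only, sets out from oxetane 4 and Grignard reagent 19, and comes back at target 23. The ketal of 4 is hydrolysed (pyridinium tosylate, wet acetone) to 1-[(2S)-2-methyloxetan-2-yl]propan-2-one F1. Addition of 19 in the presence of CeCl3 (THF, −78 °C) forms the C5–CH2 bond by carbonyl addition and should give (2RS,4R,9E,13E)-2,4-dimethyl-1-[(2S)-2-methyloxetan-2-yl]-14-phenyltetradeca-9,13-dien-2-ol F2. Ethereal H2O2 with catalytic TMSOTf opens the oxetane at the tertiary carbon with inversion to (3R,5RS,7R,12E,16E)-3-hydroperoxy-3,5,7-trimethyl-17-phenylheptadeca-12,16-diene-1,5-diol F3. Catalytic acid then ionises the tertiary alcohol, and 5-exo capture by the hydroperoxide should give, after separation from its C5 epimer, 2-[(3R,5R)-3,5-dimethyl-5-[(2R,7E,11E)-2-methyl-12-phenyldodeca-7,11-dien-1-yl]-1,2-dioxolan-3-yl]ethan-1-ol F4. Oxidation with TEMPO and PhI(OAc)2 in MeCN–H2O gives 23. This path gives up stereocontrol at C5.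

Step 3. The tertiary centre may lose configuration if the oxetane opens through an ionised pathway, and the ketal may be drawn into oligomeric peroxides under H2O2 and acid. The fallback sets out from ketone 2 and comes back at ester 9. Horner–Wadsworth–Emmons olefination (trimethyl phosphonoacetate, NaH, THF) gives methyl (2E)-3-methyl-4-(2-methyl-1,3-dioxolan-2-yl)but-2-enoate F5 (either alkene isomer serves here). Acid-catalysed perhydrolysis of the ketal in methanol (ethereal H2O2, cat. TsOH) gives methyl (2E)-5-hydroperoxy-5-methoxy-3-methylhex-2-enoate F6. Et2NH in CF3CH2OH closes the ring by 5-exo conjugate addition of the hydroperoxide to the enoate and should give methyl 2-(5-methoxy-3,5-dimethyl-1,2-dioxolan-3-yl)acetate F7, racemic at C3. Preparative chromatography on a chiral stationary phase then delivers 9. The tertiary peroxide is thus made by conjugate addition, not by substitution, at the price of a resolution.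

Step 2. Enantioface discrimination between CH3 and the ketal-bearing CH2 may be poor, and the ylide may enolise the ketone instead of adding. The fallback sets out from ketone 2 and comes back at oxetane 4. The enoate, methyl (2E)-3-methyl-4-(2-methyl-1,3-dioxolan-2-yl)but-2-enoate F5 (as in the fallback for step 3, here with the E isomer separated), is reduced with iBu2AlH to (2E)-3-methyl-4-(2-methyl-1,3-dioxolan-2-yl)but-2-en-1-ol F8. Sharpless asymmetric epoxidation (Ti(OiPr)4, D-(−)-diethyl tartrate, tBuOOH, MS 4 Å, CH2Cl2, −20 °C) should give [(2R,3R)-3-methyl-3-[(2-methyl-1,3-dioxolan-2-yl)methyl]oxiran-2-yl]methanol F9. NaAlH2(OCH2CH2OMe)2 delivers hydride to C2 and gives (3S)-3-methyl-4-(2-methyl-1,3-dioxolan-2-yl)butane-1,3-diol F10. Selective sulfonylation of the primary hydroxyl (TsCl, pyridine) gives (3S)-3-hydroxy-3-methyl-4-(2-methyl-1,3-dioxolan-2-yl)butyl 4-methylbenzenesulfonate F11. KOtBu in THF closes the oxetane (4-exo-tet, tertiary C–O bond untouched) to give 4.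

**Further compounds**

F1 | step 9 | 1-[(2S)-2-methyloxetan-2-yl]propan-2-one | CC(=O)C[C@]1(C)CCO1
F2 | step 9 | (2RS,4R,9E,13E)-2,4-dimethyl-1-[(2S)-2-methyloxetan-2-yl]-14-phenyltetradeca-9,13-dien-2-ol | C[C@H](CCCC/C=C/CC/C=C/c1ccccc1)CC(C)(O)C[C@]1(C)CCO1
F3 | step 9 | (3R,5RS,7R,12E,16E)-3-hydroperoxy-3,5,7-trimethyl-17-phenylheptadeca-12,16-diene-1,5-diol | C[C@H](CCCC/C=C/CC/C=C/c1ccccc1)CC(C)(O)C[C@@](C)(CCO)OO
F4 | step 9 | 2-[(3R,5R)-3,5-dimethyl-5-[(2R,7E,11E)-2-methyl-12-phenyldodeca-7,11-dien-1-yl]-1,2-dioxolan-3-yl]ethan-1-ol | C[C@H](CCCC/C=C/CC/C=C/c1ccccc1)C[C@]1(C)C[C@@](C)(CCO)OO1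
F5 | step 3 | methyl (2E)-3-methyl-4-(2-methyl-1,3-dioxolan-2-yl)but-2-enoate | COC(=O)/C=C(\C)CC1(C)OCCO1
F6 | step 3 | methyl (2E)-5-hydroperoxy-5-methoxy-3-methylhex-2-enoate | COC(=O)/C=C(\C)CC(C)(OC)OO
F7 | step 3 | methyl 2-(5-methoxy-3,5-dimethyl-1,2-dioxolan-3-yl)acetate, racemic at C3 | COC1(C)CC(C)(CC(=O)OC)OO1
F8 | step 2 | (2E)-3-methyl-4-(2-methyl-1,3-dioxolan-2-yl)but-2-en-1-ol | OC/C=C(\C)CC1(C)OCCO1
F9 | step 2 | [(2R,3R)-3-methyl-3-[(2-methyl-1,3-dioxolan-2-yl)methyl]oxiran-2-yl]methanol | CC1(OCCO1)C[C@@]2(C)O[C@@H]2CO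
F10 | step 2 | (3S)-3-methyl-4-(2-methyl-1,3-dioxolan-2-yl)butane-1,3-diol | CC1(OCCO1)C[C@](O)(C)CCO
F11 | step 2 | (3S)-3-hydroxy-3-methyl-4-(2-methyl-1,3-dioxolan-2-yl)butyl 4-methylbenzenesulfonate | CC1(OCCO1)C[C@](O)(C)CCOS(=O)(=O)c1ccc(C)cc1
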